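## Structural features

The target is a 1,2-di-O-acyl-sn-glycerol: glycerol C2 is S, O1 and O2 carry the same C18 acyl group, and O3 is a free primary hydroxyl. Each chain runs from the ester carbonyl C1 through two methylenes (C2, C3) into a conjugated diyne (C4≡C5–C6≡C7). The diyne is bonded directly to a trans-2,3-disubstituted oxirane (C8 and C9, both S), and three methylenes (C10–C12) lead on to a (13Z,15Z)-diene with an ethyl terminus. The only stereocentres of a chain are the two adjacent oxirane carbons. They lie far from the glycerol centre, so all five centres must be set absolutely; stereoisomers of the final diester could not be separated. The fragile groups are the alkynyl oxirane (acid, soft nucleophiles and low-valent metals, also in the SN2′ sense), the Z,Z-diene (electrophilic oxidants, radicals, hydrogenation), the diyne (strong base, reducing metals, light) and the 1,2-diester (O2→O3 acyl shift). The real difficulty is to make an enantioenriched trans oxirane between a diyne and a diene-bearing chain without an olefin-epoxidising oxidant, and then to carry it through an alcohol-to-acid oxidation, a double esterification and a last deprotection. The key step uses the fact that C8 is both an oxirane carbon and the carbon next to the diyne terminus C7, while the O–C9 bond can be made by displacing a leaving group on C9. C8 and C9 therefore map onto the carbonyl and α-carbon of a 2-chloroaldehyde.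

## Logic of the disconnections

24 ⇒ 23. The benzylic C–O bond of an ether on O3 is cut. O3 must be told apart from O1 and O2 while the chains are attached, and a 4-methoxybenzyl ether can be removed by a neutral, non-reductive, non-acidic reagent. The gain is that the regiochemistry of the diester is settled on a three-carbon building block. The forward step must be short, cold and buffered, because the freed hydroxyl can take over the neighbouring acyl group, and the oxidant must prefer the arene to the dienes.

23 ⇒ 21 + 2 × 18 (through 22). Both acyl C–O bonds are cut at once because the two chains are identical. This reduces the problem to one C18 acid and makes the end-game two-directional. The forward step needs an activation that works at a secondary hydroxyl without acid chloride, strong base or heat, and it consumes somewhat more than two equivalents of 18.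

21 ⇒ 20 ⇒ 19. The acetal C–O bonds and the ether C–O bond are cut. The glycerol stereocentre comes from the chiral pool with the right sense, since the free hydroxyl of 19 is O3. The only demand is acetal hydrolysis that leaves the ether intact.

18 ⇒ 16 (through 17) ⇒ 15. No skeletal bond is cut: C1 is taken back from acid to alcohol and the alcohol to its silyl ether (O–Si). C1 must pass the organolithium step in a form that is neither acidic nor electrophilic. The price is an alcohol-to-acid oxidation in the presence of oxirane, diyne and diene, so the oxidant must be neutral, halogen-free and unable to epoxidise.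

15 ⇒ 14. The O–C9 bond of the oxirane is cut, which leaves the C8 hydroxyl and a chloride on C9. The oxirane is then made by substitution and not by oxygen transfer to an alkene, so there is no conflict with the diene. Closure inverts C9, so the forward step needs the anti chlorohydrin and a base mild enough for the silyl ether and the diyne.

14 ⇒ 12 (as 13) + 7. The C7–C8 bond is cut between the diyne terminus and the carbinol carbon. This gives two fragments of similar size (C1–C7 and C8–C18), uses the natural polarity of acetylide and aldehyde, and lets the C9 centre of 7 set C8. The forward step must be anti-selective and must not racemise 7.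

7 ⇒ 6 ⇒ 5 ⇒ 4 ⇒ 2 + 3; 2 ⇒ 1. The C9–Cl bond is cut first (enantioselective α-chlorination of an unbranched aldehyde). The oxidation level of C8 is then lowered, the Z,Z-diene is traced back to a conjugated diyne, and the diyne is cut at its central sp–sp bond (C14–C15). The bromine is placed on the non-volatile C7 partner 2 so that gaseous 3 is used as such and in excess. The demands are a closed-shell chlorination that ignores the diene, a stereospecific cis semi-reduction that stops at the diene, and an oxidation that does not isomerise double bonds.

12 ⇒ 11 ⇒ 8 + 9 (through 10). The C(sp)–Si bond and then the C3–C4 bond are cut. All four sp carbons come from a stable, crystalline, doubly silylated butadiyne, and free butadiyne is never handled. The forward step needs clean mono-metalation of 8 and alkylation of a weakly nucleophilic diynide, which calls for a primary iodide and a dipolar cosolvent.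

## Other disconnections considered

Alternative 1: The cut is at both C5–C6 bonds, the central sp–sp bond of each diyne, after the glycerol diester has been built. In the forward key step the bis(1-bromoalkyne) diester A1 (which would come from 21 by diacylation) is coupled twice with the terminal ethynyl oxirane A2 under CuCl, NH2OH·HCl and a hindered amine (Cadiot–Chodkiewicz coupling) to give A3, the same compound as 23.
- In its favour: C1 is at the acid level from the start, so no alcohol-to-acid oxidation is run next to oxirane and diene. On this point it is better than the chosen plan. The sensitive chain would see only the coupling and the last deprotection.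
- Against it: two heterocouplings must both go to completion on one molecule, and incomplete coupling or homocoupling of A2 would give lipids of similar polarity. The amine can attack the esters or the oxirane, and a copper acetylide next to an alkynyl oxirane invites SN2′ opening. A2 is small, sensitive and needed in excess.
- Structure: both plans join the chain at the diyne and both need rather more than two equivalents of the chiral chain; on this they are equal.
- Mechanism: the coupling creates no stereocentre, so it cannot erode one, but it also does not solve the stereochemical problem. A2 would still come from 7 by the acetylide/chlorohydrin chemistry, so the question is only moved.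
- Step economy: about two steps shorter in the longest line, so it is the better plan on this count. The chosen plan is preferred for predictability, since each bond is made once with stoichiometric control.

Alternative 2: The cut is at both C–O bonds of the oxirane (O–C8 and O–C9), with the diene carried as a 1,3-diyne. In the forward key step the E-enetriyne A4 is epoxidised at C8=C9 by the dioxirane formed from KHSO5 (as the triple salt 2KHSO5·KHSO4·K2SO4) and the chiral ketone A5 (Shi epoxidation), which would give A6.
- In its favour: both oxirane centres come from catalyst control and alkene geometry in one step. No configurationally labile intermediate is involved and no syn/anti question arises; on these two points it is better than the chosen plan. Conjugated E-enynes are good substrates, and the diyne is inert to the dioxirane.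
- Against it: the Z,Z-diene must then be made by semi-reduction with the alkynyl oxirane already present, where reducing metals can open the propargylic C–O bond. A5 is the enantiomer that does not come from the cheap natural sugar and is used at substantial loading. After the epoxidation, C-desilylation and an sp–sp coupling are still needed to add C1–C5, which leads into the end-game of alternative 1.
- Structure: two C–O bonds are formed instead of one C–C and one C–O bond.
- Mechanism: external (reagent) control against internal (substrate) control; the expected levels of enantioselectivity of the two catalytic steps are comparable, so they are equal on this point.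
- Step economy: several steps longer, because A4 needs its own enyne and diyne construction and the diene has to be unmasked later.

Alternative 3: The cut is at C10–C11, an sp3–sp3 bond remote from all functionality. In the forward key step the epoxy triflate A7 is displaced at its primary carbon by the homoallylic Grignard reagent A8 with catalytic CuI, the oxirane staying closed, to give A9.
- In its favour: both oxirane centres would come from the chiral pool in full enantiopurity, with the trans geometry fixed from the start. This is better than an organocatalytic step whose selectivity limits the isomeric purity of a two-chain product. The key step forms no stereocentre and cannot erode one.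
- Against it: A7 is a highly reactive electrophile that takes several steps to make. A8 carries a Z double bond in the homoallylic position, where reversible closure to a cyclopropylmethyl magnesium species can scramble the geometry, and its bromide needs a Z,Z-diene synthesis of its own. After the coupling, A9 still needs desilylation, oxidation to an epimerisable epoxy aldehyde, one-carbon homologation to A2 and the diyne coupling.
- Structure: the joint lies in the saturated spacer and not at the diyne.
- Mechanism: copper-catalysed SN2 at a primary triflate against carbonyl addition; both are reliable reaction types, so they are equal on this point.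
- Step economy: clearly worse, with a longest line in the high teens.

Key step: step 8

Assumptions (remarks on the chemistry):
- The steric model for enamines of 2,5-diphenylpyrrolidine is taken to hold, so that the (2S,5S) amine gives the 2R chloride; if the sense were the reverse, the (2R,5R) amine would be used with no other change.
- Compounds 9 and 19 are taken as commercial.

## Route

Step 1
Reactants: 1 hept-6-yn-1-ol
Product: 2 7-bromohept-6-yn-1-ol
Conditions: NBS (1.1 equiv), AgNO3 (10 mol %), acetone, rt, dark
Reagents that add atoms: N-bromosuccinimide, O=C1CCC(=O)N1Br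
Why: Silver-catalysed electrophilic bromination of the terminal C(sp)–H bond (through the silver acetylide) is selective for the alkyne and leaves the primary alcohol alone; putting the halogen on the non-volatile C7 partner lets gaseous 3 be used as such.

Step 2
Reactants: 2 7-bromohept-6-yn-1-ol; 3 but-1-yne
Product: 4 undeca-6,8-diyn-1-ol
Conditions: 3 (4 equiv, condensed at −20 °C), CuCl (5 mol %), NH2OH·HCl (0.3 equiv), n-BuNH2 (30% aq.), MeOH, 0 °C, slow addition of 2
Reagents that add atoms: none
Why: Cadiot–Chodkiewicz coupling: the copper acetylide of 3 substitutes the bromoalkyne and forms the C(sp)–C(sp) bond; excess 3, slow addition of 2 and NH2OH·HCl (which keeps the copper monovalent) suppress homocoupling.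

Step 3
Reactants: 4 undeca-6,8-diyn-1-ol
Product: 5 (6Z,8Z)-undeca-6,8-dien-1-ol
Conditions: Zn dust activated with Cu(OAc)2 and AgNO3 (excess), MeOH/H2O 1:1, rt to 40 °C, Ar, dark
Reagents that add atoms: none
Why: Boland-type semi-reduction with activated zinc delivers hydrogen cis to conjugated triple bonds only and stops at the alkene, so both alkynes should become Z alkenes; the alcohol is inert and no stereocentre is involved.

Step 4
Reactants: 5 (6Z,8Z)-undeca-6,8-dien-1-ol
Product: 6 (6Z,8Z)-undeca-6,8-dienal
Conditions: TEMPO (2,2,6,6-tetramethylpiperidin-1-oxyl, 10 mol %), PhI(OAc)2 (1.1 equiv), CH2Cl2, rt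
Reagents that add atoms: none
Why: Nitroxyl-catalysed (oxoammonium) oxidation of the primary alcohol stops at the aldehyde in anhydrous CH2Cl2 and needs no acid, base or radical chain that could isomerise the Z,Z-diene.

Step 5
Reactants: 6 (6Z,8Z)-undeca-6,8-dienal
Product: 7 (2R,6Z,8Z)-2-chloroundeca-6,8-dienal
Conditions: (2S,5S)-2,5-diphenylpyrrolidine (10 mol %), NCS (1.2 equiv), CH2Cl2, 0 °C to rt; pentane, filtration, cold concentration; used at once
Reagents that add atoms: N-chlorosuccinimide, O=C1CCC(=O)N1Cl
Why: Enamine catalysis: the C2-symmetric secondary amine forms an E-enamine with 6, and NCS chlorinates its α-carbon on the face remote from the flanking phenyl group, which sets the 2R centre (C9 of the chain); the closed-shell electrophilic pathway leaves the diene alone, and the product is not chromatographed because it racemises through its enol.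

Step 6
Reactants: 8 1,4-bis(trimethylsilyl)buta-1,3-diyne; 9 tert-butyl(3-iodopropoxy)dimethylsilane
Product: 11 tert-butyl(dimethyl){[7-(trimethylsilyl)hepta-4,6-diyn-1-yl]oxy}silane, via lithium silylbutadiynide 10 (not isolated)
Conditions: MeLi·LiBr (1.0 equiv), THF, −78 °C to rt, 3 h; then 9 (0.9 equiv), DMPU, −78 °C to rt
Reagents that add atoms: none
Why: MeLi·LiBr cleaves one C(sp)–Si bond of 8 (the resulting anion deactivates the second silyl group), and lithium diynide 10 is alkylated by the primary iodide in an SN2 reaction helped by the dipolar cosolvent, which forms the C3–C4 bond.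

Step 7
Reactants: 11 tert-butyl(dimethyl){[7-(trimethylsilyl)hepta-4,6-diyn-1-yl]oxy}silane
Product: 12 tert-butyl(hepta-4,6-diyn-1-yloxy)dimethylsilane
Conditions: K2CO3 (0.2 equiv), MeOH/THF, rt, 1 h; used at once
Reagents that add atoms: none
Why: Base-catalysed methanolysis cleaves the C(sp)–SiMe3 bond selectively, the O–Si(t-Bu)Me2 ether being far slower to solvolyse; the terminal diyne is used directly because such compounds darken on storage.

Step 8
Reactants: 12 tert-butyl(hepta-4,6-diyn-1-yloxy)dimethylsilane; 7 (2R,6Z,8Z)-2-chloroundeca-6,8-dienal
Product: 14 (8S,9R,13Z,15Z)-1-[tert-butyl(dimethyl)silyl]oxy-9-chlorooctadeca-13,15-dien-4,6-diyn-8-ol, via lithium diynide 13 (not isolated)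
Conditions: 12 (1.3 equiv), n-BuLi (1.2 equiv), THF, −78 °C, 30 min; then 7 (1.0 equiv) in THF, −78 °C; AcOH/THF quench at −78 °C
Reagents that add atoms: none
Why: Metalation of 12 with n-BuLi gives lithium diynide 13, which attacks the carbonyl carbon of 7 in a 1,2-addition and forms the C7–C8 bond; the closest known reaction type is the anti-selective addition of lithium acetylides to enantioenriched α-chloroaldehydes, used as an entry to trans-epoxides. No ring is closed in this step. The one new stereocentre, C8, is controlled by the existing C9 centre: in the Cornforth-type transition state the C–Cl and C=O dipoles are antiperiplanar and the slim, non-chelating acetylide passes the C9 hydrogen and not the C10 chain, which leads to the 1,2-anti (8S,9R) chlorohydrin. The selectivity needed is anti over syn, and it is secured by the α-chlorine itself, by the absence of a chelating metal and by the low temperature. The second requirement, retention of the labile C9 configuration, is met by adding 7 last to a slight deficit of base at −78 °C, so that no n-BuLi remains and the only base is the weakly basic diynide, and by the cold AcOH quench, which removes the lithium alkoxide before it can act as a base. The silyl ether, the internal diyne and the Z,Z-diene are spectators.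

Step 9
Reactants: 14 (8S,9R,13Z,15Z)-1-[tert-butyl(dimethyl)silyl]oxy-9-chlorooctadeca-13,15-dien-4,6-diyn-8-ol
Product: 15 tert-butyl(dimethyl)({7-[(2S,3S)-3-[(4Z,6Z)-nona-4,6-dien-1-yl]oxiran-2-yl]hepta-4,6-diyn-1-yl}oxy)silane
Conditions: K2CO3 (2 equiv), MeOH, 0 °C to rt
Reagents that add atoms: none
Why: Intramolecular Williamson reaction: the propargylic C8 alkoxide, accessible with carbonate, displaces chloride at C9 in a 3-exo-tet closure with inversion, so the anti (8S,9R) chlorohydrin should give the trans (8S,9S) oxirane; C8 is untouched and the silyl ether survives.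

Step 10
Reactants: 15 tert-butyl(dimethyl)({7-[(2S,3S)-3-[(4Z,6Z)-nona-4,6-dien-1-yl]oxiran-2-yl]hepta-4,6-diyn-1-yl}oxy)silane
Product: 16 7-[(2S,3S)-3-[(4Z,6Z)-nona-4,6-dien-1-yl]oxiran-2-yl]hepta-4,6-diyn-1-ol
Conditions: Bu4NF (1.2 equiv), THF, 0 °C
Reagents that add atoms: none
Why: Fluoride-induced cleavage of the Si–O bond; oxirane, diyne and diene are inert to Bu4NF at 0 °C.

Step 11
Reactants: 16 7-[(2S,3S)-3-[(4Z,6Z)-nona-4,6-dien-1-yl]oxiran-2-yl]hepta-4,6-diyn-1-ol
Product: 18 7-[(2S,3S)-3-[(4Z,6Z)-nona-4,6-dien-1-yl]oxiran-2-yl]hepta-4,6-diynoic acid, via epoxy diynal 17 (not isolated)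
Conditions: TEMPO (20 mol %), PhI(OAc)2 (2.4 equiv), MeCN/pH 7 phosphate buffer 1:1, 0 °C to rt
Reagents that add atoms: water, O
Why: Nitroxyl-catalysed oxidation with PhI(OAc)2 in aqueous acetonitrile takes the primary alcohol to aldehyde 17 and, through its hydrate, on to the acid; the buffered medium contains no electrophilic halogen and no peracid, so oxirane, diyne and Z,Z-diene should be spared.

Step 12
Reactants: 19 [(4S)-2,2-dimethyl-1,3-dioxolan-4-yl]methanol
Product: 20 (4S)-4-{[(4-methoxyphenyl)methoxy]methyl}-2,2-dimethyl-1,3-dioxolane
Conditions: NaH (1.2 equiv), 4-methoxybenzyl chloride (1.1 equiv), Bu4NI (5 mol %), THF/DMF, 0 °C to rt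
Reagents that add atoms: 4-methoxybenzyl chloride, COc1ccc(CCl)cc1
Why: Williamson etherification of the only free hydroxyl (O3 of the glycerol unit); the stereocentre is not involved.

Step 13
Reactants: 20 (4S)-4-{[(4-methoxyphenyl)methoxy]methyl}-2,2-dimethyl-1,3-dioxolane
Product: 21 (2R)-3-[(4-methoxyphenyl)methoxy]propane-1,2-diol (3-O-(4-methoxybenzyl)-sn-glycerol)
Conditions: AcOH/H2O 4:1, 40 °C
Reagents that add atoms: none
Why: Acid-catalysed acetal hydrolysis in aqueous acetic acid removes the isopropylidene group and leaves the 4-methoxybenzyl ether; the stereocentre is untouched, and the change of descriptor to R is a priority effect only.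

Step 14
Reactants: 21 (2R)-3-[(4-methoxyphenyl)methoxy]propane-1,2-diol; 18 7-[(2S,3S)-3-[(4Z,6Z)-nona-4,6-dien-1-yl]oxiran-2-yl]hepta-4,6-diynoic acid
Product: 23 3-O-(4-methoxybenzyl)-1,2-bis-O-{7-[(2S,3S)-3-[(4Z,6Z)-nona-4,6-dien-1-yl]oxiran-2-yl]hepta-4,6-diynoyl}-sn-glycerol, via monoester 22 (not isolated)
Conditions: 18 (2.4 equiv), N,N′-dicyclohexylcarbodiimide (2.6 equiv), 4-(dimethylamino)pyridine (0.5 equiv), CH2Cl2, 0 °C to rt
Reagents that add atoms: none
Why: Steglich esterification: the carbodiimide activates 18, and 4-(dimethylamino)pyridine transfers the acyl group first to the primary hydroxyl (22) and then to the secondary one; the neutral conditions avoid an acid chloride and so protect the oxiranes, and no stereocentre is at risk.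

Step 15
Reactants: 23 3-O-(4-methoxybenzyl)-1,2-bis-O-{7-[(2S,3S)-3-[(4Z,6Z)-nona-4,6-dien-1-yl]oxiran-2-yl]hepta-4,6-diynoyl}-sn-glycerol
Product: 24 1,2-bis-O-{7-[(2S,3S)-3-[(4Z,6Z)-nona-4,6-dien-1-yl]oxiran-2-yl]hepta-4,6-diynoyl}-sn-glycerol (CNP0301966.1)
Conditions: 2,3-dichloro-5,6-dicyano-1,4-benzoquinone (DDQ, 1.3 equiv), CH2Cl2/pH 7 phosphate buffer 10:1, 0 °C; chromatography on boric-acid-treated silica
Reagents that add atoms: none
Why: Oxidative cleavage of the 4-methoxybenzyl ether by DDQ (benzylic hydride abstraction through a charge-transfer complex, then hydrolysis of the oxocarbenium ion) runs under neutral buffered conditions, which disfavour O2→O3 acyl migration; the arene is a better donor than the Z,Z-dienes, which are also poor Diels–Alder partners because their s-cis form is strained.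

## Compound list

1 | hept-6-yn-1-ol | C#CCCCCCO | starting material
2 | 7-bromohept-6-yn-1-ol | BrC#CCCCCCO | intermediate
3 | but-1-yne | CCC#C | starting material
4 | undeca-6,8-diyn-1-ol | CCC#CC#CCCCCCO | intermediate
5 | (6Z,8Z)-undeca-6,8-dien-1-ol | CC/C=C\C=C/CCCCCO | intermediate
6 | (6Z,8Z)-undeca-6,8-dienal | CC/C=C\C=C/CCCCC=O | intermediate
7 | (2R,6Z,8Z)-2-chloroundeca-6,8-dienal | O=C[C@H](Cl)CCC/C=C\C=C/CC | intermediate
8 | 1,4-bis(trimethylsilyl)buta-1,3-diyne | C[Si](C)(C)C#CC#C[Si](C)(C)C | starting material
9 | tert-butyl(3-iodopropoxy)dimethylsilane | CC(C)(C)[Si](C)(C)OCCCI | starting material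
10 | lithium 4-(trimethylsilyl)buta-1,3-diyn-1-ide | [Li]C#CC#C[Si](C)(C)C | intermediate
11 | tert-butyl(dimethyl){[7-(trimethylsilyl)hepta-4,6-diyn-1-yl]oxy}silane | C[Si](C)(C)C#CC#CCCCO[Si](C)(C)C(C)(C)C | intermediate
12 | tert-butyl(hepta-4,6-diyn-1-yloxy)dimethylsilane | C#CC#CCCCO[Si](C)(C)C(C)(C)C | intermediate
13 | lithium 7-[tert-butyl(dimethyl)silyl]oxyhepta-1,3-diyn-1-ide | [Li]C#CC#CCCCO[Si](C)(C)C(C)(C)C | intermediate
14 | (8S,9R,13Z,15Z)-1-[tert-butyl(dimethyl)silyl]oxy-9-chlorooctadeca-13,15-dien-4,6-diyn-8-ol | CC(C)(C)[Si](C)(C)OCCCC#CC#C[C@H](O)[C@H](Cl)CCC/C=C\C=C/CC | intermediate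
15 | tert-butyl(dimethyl)({7-[(2S,3S)-3-[(4Z,6Z)-nona-4,6-dien-1-yl]oxiran-2-yl]hepta-4,6-diyn-1-yl}oxy)silane | CC(C)(C)[Si](C)(C)OCCCC#CC#C[C@@H]1O[C@H]1CCC/C=C\C=C/CC | intermediate
16 | 7-[(2S,3S)-3-[(4Z,6Z)-nona-4,6-dien-1-yl]oxiran-2-yl]hepta-4,6-diyn-1-ol | OCCCC#CC#C[C@@H]1O[C@H]1CCC/C=C\C=C/CC | intermediate
17 | 7-[(2S,3S)-3-[(4Z,6Z)-nona-4,6-dien-1-yl]oxiran-2-yl]hepta-4,6-diynal | O=CCCC#CC#C[C@@H]1O[C@H]1CCC/C=C\C=C/CC | intermediate
18 | 7-[(2S,3S)-3-[(4Z,6Z)-nona-4,6-dien-1-yl]oxiran-2-yl]hepta-4,6-diynoic acid | OC(=O)CCC#CC#C[C@@H]1O[C@H]1CCC/C=C\C=C/CC | intermediate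
19 | [(4S)-2,2-dimethyl-1,3-dioxolan-4-yl]methanol | OC[C@H]1COC(C)(C)O1 | starting material
20 | (4S)-4-{[(4-methoxyphenyl)methoxy]methyl}-2,2-dimethyl-1,3-dioxolane | COc1ccc(COC[C@H]2COC(C)(C)O2)cc1 | intermediate
21 | (2R)-3-[(4-methoxyphenyl)methoxy]propane-1,2-diol | OC[C@H](COCc1ccc(OC)cc1)O | intermediate
22 | (2S)-2-hydroxy-3-[(4-methoxyphenyl)methoxy]propyl 7-[(2S,3S)-3-[(4Z,6Z)-nona-4,6-dien-1-yl]oxiran-2-yl]hepta-4,6-diynoate | CC/C=C\C=C/CCC[C@@H]1O[C@H]1C#CC#CCCC(=O)OC[C@H](COCc2ccc(OC)cc2)O | intermediate
23 | (2S)-3-[(4-methoxyphenyl)methoxy]propane-1,2-diyl bis{7-[(2S,3S)-3-[(4Z,6Z)-nona-4,6-dien-1-yl]oxiran-2-yl]hepta-4,6-diynoate} | CC/C=C\C=C/CCC[C@@H]1O[C@H]1C#CC#CCCC(=O)OC[C@H](COCc2ccc(OC)cc2)OC(=O)CCC#CC#C[C@@H]3O[C@H]3CCC/C=C\C=C/CC | intermediate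
24 | (2S)-3-hydroxypropane-1,2-diyl bis{7-[(2S,3S)-3-[(4Z,6Z)-nona-4,6-dien-1-yl]oxiran-2-yl]hepta-4,6-diynoate} | CC/C=C\C=C/CCC[C@@H]1O[C@H]1C#CC#CCCC(=O)OC[C@H](CO)OC(=O)CCC#CC#C[C@@H]1O[C@H]1CCC/C=C\C=C/CC | target

## Step count and least certain steps

Total step count: 15. Longest linear sequence: 11 steps (steps 1–5, 8–11, 14, 15); the diyne branch (steps 6, 7) and the glycerol branch (steps 12, 13) are two steps each.

Step 8 (key step). The likely failure is slow addition of the stabilised, weakly nucleophilic diynyl lithium, which leaves time for enolisation of the chloroaldehyde (loss of configuration at C9) and erodes the anti preference; attack of n-BuLi on the conjugated diyne during metalation is a second risk. The fallback sets out from 7 and uses the smallest and fastest acetylide. Lithium (trimethylsilyl)acetylide (from ethynyltrimethylsilane and n-BuLi, THF, −78 °C) is added to 7 to give (3S,4R,8Z,10Z)-4-chloro-1-(trimethylsilyl)trideca-8,10-dien-1-yn-3-ol F1. K2CO3 in MeOH then closes the oxirane and removes the C-silyl group in one operation to give (2S,3S)-2-ethynyl-3-[(4Z,6Z)-nona-4,6-dien-1-yl]oxirane F2 (the same compound as A2). Commercial tert-butyl(dimethyl)(pent-4-yn-1-yloxy)silane F3 is brominated (NBS, AgNO3) to [(5-bromopent-4-yn-1-yl)oxy](tert-butyl)dimethylsilane F4, and a single Cadiot–Chodkiewicz coupling of F2 with F4 (CuCl, NH2OH·HCl, n-BuNH2) comes back to the route at 15.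

Step 5. The likely failure is loss of enantiopurity through enolisation during concentration and storage, together with a second chlorination; the selectivity of the catalyst also sets the ceiling for the isomeric purity of the two-chain product. The fallback sets out from 6: the chlorination is run as before, and NaBH4 in MeOH is added to the same flask at 0 °C to give the configurationally stable (2R,6Z,8Z)-2-chloroundeca-6,8-dien-1-ol F5. This alcohol can be chromatographed, assayed for enantiopurity and stored. Oxidation with Dess–Martin periodinane (NaHCO3, CH2Cl2, 0 °C) immediately before step 8 comes back to the route at 7.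

Step 3. The likely failure is a reduction that stalls after the first triple bond, or partial over-reduction and Z-to-E isomerisation on the metal surface, because the diyne is flanked only by alkyl groups and has no nearby coordinating group. The fallback sets out from 4 and replaces electron transfer by hydroboration: dicyclohexylborane (3.3 equiv, one consumed by the hydroxyl; THF, 0 °C) adds syn to both triple bonds, AcOH at 55 °C cleaves both alkenyl–boron bonds with retention, and NaOH/H2O2 removes the boron residues. It comes back to the route at 5 and makes no new isolated compound (F0).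

Step 15. The likely failure is acyl migration from O2 to the freed O3 during reaction, work-up or chromatography, and oxidative damage to the two dienes by the quinone. The fallback sets out from 19 and 18 and replaces the oxidatively cleaved ether by a silyl ether. Compound 19 is silylated (t-BuPh2SiCl, imidazole) to tert-butyl{[(4R)-2,2-dimethyl-1,3-dioxolan-4-yl]methoxy}diphenylsilane F6 and hydrolysed (AcOH/H2O) to 3-O-[tert-butyl(diphenyl)silyl]-sn-glycerol F7. Diacylation with 18 as in step 14 gives 3-O-[tert-butyl(diphenyl)silyl]-1,2-bis-O-{7-[(2S,3S)-3-[(4Z,6Z)-nona-4,6-dien-1-yl]oxiran-2-yl]hepta-4,6-diynoyl}-sn-glycerol F8, and HF·pyridine buffered with pyridine (THF, 0 °C) removes the silyl group and comes back to the route at 24.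

Step 11. The likely failure is stalling at the aldehyde stage because hydrate formation is slow, slow opening of the oxirane by the acetic acid released, or attack of the oxoammonium species on the diene during the long second stage. The fallback sets out from 16 and separates the two oxidations: Dess–Martin periodinane (NaHCO3, CH2Cl2, 0 °C) gives 17, which is isolated, and a Pinnick oxidation (NaClO2, NaH2PO4, 2-methylbut-2-ene in excess, t-BuOH/H2O, 0 °C) comes back to the route at 18. No new compound is made (F0).

## Further compounds

F1 | step 8 | (3S,4R,8Z,10Z)-4-chloro-1-(trimethylsilyl)trideca-8,10-dien-1-yn-3-ol | C[Si](C)(C)C#C[C@H](O)[C@H](Cl)CCC/C=C\C=C/CC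
F2 | step 8 | (2S,3S)-2-ethynyl-3-[(4Z,6Z)-nona-4,6-dien-1-yl]oxirane | C#C[C@@H]1O[C@H]1CCC/C=C\C=C/CC
F3 | step 8 | tert-butyl(dimethyl)(pent-4-yn-1-yloxy)silane | C#CCCCO[Si](C)(C)C(C)(C)C
F4 | step 8 | [(5-bromopent-4-yn-1-yl)oxy](tert-butyl)dimethylsilane | BrC#CCCCO[Si](C)(C)C(C)(C)C
F5 | step 5 | (2R,6Z,8Z)-2-chloroundeca-6,8-dien-1-ol | OC[C@H](Cl)CCC/C=C\C=C/CC
F0 | step 3 | none | none
F6 | step 15 | tert-butyl{[(4R)-2,2-dimethyl-1,3-dioxolan-4-yl]methoxy}diphenylsilane | CC(C)(C)[Si](c1ccccc1)(c1ccccc1)OC[C@H]1COC(C)(C)O1
F7 | step 15 | (2R)-3-{[tert-butyl(diphenyl)silyl]oxy}propane-1,2-diol | OC[C@H](CO[Si](c1ccccc1)(c1ccccc1)C(C)(C)C)O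
F8 | step 15 | (2R)-3-{[tert-butyl(diphenyl)silyl]oxy}propane-1,2-diyl bis{7-[(2S,3S)-3-[(4Z,6Z)-nona-4,6-dien-1-yl]oxiran-2-yl]hepta-4,6-diynoate} | CC/C=C\C=C/CCC[C@@H]1O[C@H]1C#CC#CCCC(=O)OC[C@H](CO[Si](c2ccccc2)(c2ccccc2)C(C)(C)C)OC(=O)CCC#CC#C[C@@H]3O[C@H]3CCC/C=C\C=C/CC
F0 | step 11 | none | none
A1 | alternative 1 | (2S)-3-[(4-methoxyphenyl)methoxy]propane-1,2-diyl bis(5-bromopent-4-ynoate) | BrC#CCCC(=O)OC[C@H](COCc1ccc(OC)cc1)OC(=O)CCC#CBr
A2 | alternative 1 | (2S,3S)-2-ethynyl-3-[(4Z,6Z)-nona-4,6-dien-1-yl]oxirane | C#C[C@@H]1O[C@H]1CCC/C=C\C=C/CC
A3 | alternative 1 | (2S)-3-[(4-methoxyphenyl)methoxy]propane-1,2-diyl bis{7-[(2S,3S)-3-[(4Z,6Z)-nona-4,6-dien-1-yl]oxiran-2-yl]hepta-4,6-diynoate} | CC/C=C\C=C/CCC[C@@H]1O[C@H]1C#CC#CCCC(=O)OC[C@H](COCc2ccc(OC)cc2)OC(=O)CCC#CC#C[C@@H]3O[C@H]3CCC/C=C\C=C/CC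
A4 | alternative 2 | [(3E)-tridec-3-ene-1,8,10-triyn-1-yl]tri(propan-2-yl)silane | CC(C)[Si](C(C)C)(C(C)C)C#C/C=C/CCCC#CC#CCC
A5 | alternative 2 | 1,2:4,5-di-O-isopropylidene-β-L-erythro-2,3-hexodiulo-2,6-pyranose | C1[C@@H]2OC(C)(C)O[C@@H]2C(=O)[C@@]3(O1)COC(C)(C)O3
A6 | alternative 2 | tri(propan-2-yl){[(2S,3S)-3-(nona-4,6-diyn-1-yl)oxiran-2-yl]ethynyl}silane | CC(C)[Si](C(C)C)(C(C)C)C#C[C@@H]1O[C@H]1CCCC#CC#CCC
A7 | alternative 3 | [(2S,3S)-3-({[tert-butyl(diphenyl)silyl]oxy}methyl)oxiran-2-yl]methyl trifluoromethanesulfonate | CC(C)(C)[Si](c1ccccc1)(c1ccccc1)OC[C@@H]1O[C@H]1COS(=O)(=O)C(F)(F)F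
A8 | alternative 3 | (3Z,5Z)-octa-3,5-dien-1-ylmagnesium bromide | CC/C=C\C=C/CC[Mg]Br
A9 | alternative 3 | tert-butyl{[(2S,3S)-3-[(4Z,6Z)-nona-4,6-dien-1-yl]oxiran-2-yl]methoxy}diphenylsilane | CC(C)(C)[Si](c1ccccc1)(c2ccccc2)OC[C@@H]3O[C@H]3CCC/C=C\C=C/CC
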